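**Plan**

- Retrosynthesis: ring C of the middle unit (M) is cut at C2–C3 and C4–C4a (formal [4+2]) into acetal 14, which already carries the upper unit (T) on a resorcinol ring, and enol acetate 21 of the lower unit (B). The T-C4–aryl bond is then cut to 4-activated epicatechin 4 plus cyclohexane-1,3-dione (a masked 2-substituted resorcinol), and the B-C8–vinyl bond to bromide 17 plus boronate 18.
- Forward: T (from (−)-epicatechin) is alkylated at C4 by the dione, which is O-benzylated and aromatised to ring A of M (10). The phenol is made into an O-aryl O-methyl acetal of 3,4-dibenzyloxybenzaldehyde (14). B (from (+)-catechin) gets a 2-acetoxyvinyl group at C8 (21). Step 14 builds ring C of M and joins the halves; deacetylation and hydrogenolysis finish.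
- Enabling feature: in M, O1 sits on aromatic C8a whose neighbour C4a is free and electron-rich, C2 is benzylic to a catechol ring, and C4 is benzylic to the 2,4,6-trioxygenated ring A of B. So C4a=C8a–O1=C2 can serve as an aryl oxocarbenium (cationic 2-oxa-diene) and C3=C4 as an enol ester whose C4 cation is stabilised by ring A of B. C8 of M carries T, so only C4a can close.
- Stereochemistry: T and B centres come from the chiral pool; T-C4 (4β) from attack anti to the 3-acetoxy group. In step 14, M-C2 is set by the chiral counter-anion (both acetal epimers and both enol acetate isomers converge), M-C3 by syn topicity of the C2–C3 bond formation, and M-C4 by ring closure anti to the C3 acetoxy group.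

Key step: step 14

Remark: the target is read as epicatechin-(4β→8)-epifisetinidol-(4β→8)-catechin (T 2R,3R,4R; M 2,3-cis-3,4-trans with 7-OH only; B 2R,3S). The acid antipode in step 14 is the one whose anion covers the Re face of C2 in ion 22; it would be fixed on a small model acetal/enol acetate pair.

**Route**

Step 1
Reactants: 1 (−)-epicatechin
Product: 2 5,7,3',4'-tetra-O-benzyl-(−)-epicatechin
Conditions: BnBr (4.4 equiv), K2CO3, DMF, 0 °C → rt
Reagents that add atoms: benzyl bromide BrCc1ccccc1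
Why: Williamson etherification of the four phenols leaves the secondary alcohol free and, at this temperature, should not open the pyran ring, so C2 and C3 are untouched.

Step 2
Reactants: 2 5,7,3',4'-tetra-O-benzyl-(−)-epicatechin
Product: 3 3-O-acetyl-5,7,3',4'-tetra-O-benzyl-(−)-epicatechin
Conditions: Ac2O, pyridine, DMAP (cat.), rt
Reagents that add atoms: acetic anhydride CC(=O)OC(C)=O
Why: DMAP-catalysed acylation of the only free hydroxyl gives the acetate that later directs attack at C4 and keeps the alcohol out of the cationic steps.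

Step 3
Reactants: 3 3-O-acetyl-5,7,3',4'-tetra-O-benzyl-(−)-epicatechin
Product: 4 3-O-acetyl-4β-(2-ethoxyethoxy)-5,7,3',4'-tetra-O-benzyl-(−)-epicatechin
Conditions: DDQ (2 equiv), 2-ethoxyethanol (5 equiv), CH2Cl2, rt
Reagents that add atoms: 2-ethoxyethanol CCOCCO
Why: DDQ hydride abstraction at C4–H (benzylic to the phloroglucinol-type ring A) and capture of the cation by the alcohol anti to the axial 3-acetoxy group should give the 4β (3,4-trans) ether, the usual C4 activation of benzylated flavan-3-ols.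

Step 4
Reactants: 4 3-O-acetyl-4β-(2-ethoxyethoxy)-5,7,3',4'-tetra-O-benzyl-(−)-epicatechin and 5 cyclohexane-1,3-dione (3 equiv)
Product: 6 2-(3-O-acetyl-5,7,3',4'-tetra-O-benzylepicatechin-4β-yl)cyclohexane-1,3-dione
Conditions: TMSOTf (0.3 equiv), CH2Cl2/MeCN, −40 → 0 °C
Reagents that add atoms: none
Why: Lewis-acid SN1 substitution at C4 (the reaction type of flavan C4 couplings, here with a 1,3-dicarbonyl as carbon nucleophile): C2 of the dione enol is the only carbon nucleophile, O-alkylation is reversible under acid, and attack anti to the participating 3-acetoxy group sets 4β (3,4-trans).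

Step 5
Reactants: 6 2-(3-O-acetyl-5,7,3',4'-tetra-O-benzylepicatechin-4β-yl)cyclohexane-1,3-dione
Product: 7 3-benzyloxy-2-(3-O-acetyl-5,7,3',4'-tetra-O-benzylepicatechin-4β-yl)cyclohex-2-en-1-one
Conditions: BnBr (1.2 equiv), Cs2CO3, DMF, rt
Reagents that add atoms: benzyl bromide BrCc1ccccc1
Why: O-alkylation of the vinylogous acid (Williamson type) is expected because the bulky flavanyl group at C2 blocks C-alkylation; the two carbonyls are equivalent, so one product forms.

Step 6
Reactants: 7 3-benzyloxy-2-(3-O-acetyl-5,7,3',4'-tetra-O-benzylepicatechin-4β-yl)cyclohex-2-en-1-one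
Product: 10 3-benzyloxy-2-(3-O-acetyl-5,7,3',4'-tetra-O-benzylepicatechin-4β-yl)phenol, via silyl dienol ether 8 (not isolated), via aryl silyl ether 9 (not isolated)
Conditions: TMSOTf, Et3N, CH2Cl2, 0 °C; hexane, filtration of the ammonium salt; DDQ, CH2Cl2, 0 °C; aq. NaHCO3/MeOH work-up
Reagents that add atoms: none
Why: Soft enolisation gives a 1,3-cyclohexadiene that DDQ dehydrogenates (silyl enol ether oxidation, driven by aromatisation) to the resorcinol mono-benzyl ether, whose labile aryl–O–TMS bond hydrolyses on work-up; no stereocentre is touched.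

Step 7
Reactants: 11 3,4-bis(benzyloxy)benzaldehyde
Product: 12 3,4-bis(benzyloxy)benzaldehyde dimethyl acetal
Conditions: HC(OMe)3, p-TsOH (cat.), MeOH, rt; Et3N quench
Reagents that add atoms: trimethyl orthoformate COC(OC)OC
Why: Acid-catalysed acetalisation, driven by the orthoformate as water scavenger.

Step 8
Reactants: 10 3-benzyloxy-2-(3-O-acetyl-5,7,3',4'-tetra-O-benzylepicatechin-4β-yl)phenol and 12 3,4-bis(benzyloxy)benzaldehyde dimethyl acetal
Product: 14 1-benzyloxy-3-{[3,4-bis(benzyloxy)phenyl](methoxy)methoxy}-2-(3-O-acetyl-5,7,3',4'-tetra-O-benzylepicatechin-4β-yl)benzene (both epimers at the acetal carbon), via α-chloro ether 13 (not isolated)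
Conditions: 12, AcCl, ZnBr2 (1 mol %), CH2Cl2, 0 °C; then 10, i-Pr2NEt, CH2Cl2, 0 °C → rt; Et3N-deactivated silica
Reagents that add atoms: none
Why: Acetal/acyl chloride exchange gives the α-chloro ether, which O-alkylates the phenol under basic conditions (as in MOM protection) so the acid-labile mixed acetal survives; the acetal epimers do not matter because this carbon becomes planar in step 14.

Step 9
Reactants: 15 (+)-catechin
Product: 16 5,7,3',4'-tetra-O-benzyl-(+)-catechin
Conditions: BnBr (4.4 equiv), K2CO3, DMF, 0 °C → rt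
Reagents that add atoms: benzyl bromide BrCc1ccccc1
Why: Williamson etherification of the four phenols as in step 1, without touching C2, C3 or the alcohol.

Step 10
Reactants: 16 5,7,3',4'-tetra-O-benzyl-(+)-catechin
Product: 17 8-bromo-5,7,3',4'-tetra-O-benzyl-(+)-catechin
Conditions: NBS (1.0 equiv), CH2Cl2, −78 °C → rt
Reagents that add atoms: N-bromosuccinimide O=C1CCC(=O)N1Br
Why: Electrophilic aromatic bromination, which in 5,7-di-O-benzyl flavan-3-ols goes selectively to C8.

Step 11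
Reactants: 17 8-bromo-5,7,3',4'-tetra-O-benzyl-(+)-catechin and 18 (E)-2-(2-ethoxyvinyl)-4,4,5,5-tetramethyl-1,3,2-dioxaborolane
Product: 19 8-[(E)-2-ethoxyvinyl]-5,7,3',4'-tetra-O-benzyl-(+)-catechin
Conditions: Pd(OAc)2 (5 mol %), SPhos (10 mol %), K3PO4, 1,4-dioxane/H2O, 80 °C
Reagents that add atoms: none
Why: Suzuki–Miyaura coupling; the SPhos catalyst is suited to di-ortho-alkoxy aryl bromides, the alkenyl group transfers with retention, and the free alcohol is tolerated.

Step 12
Reactants: 19 8-[(E)-2-ethoxyvinyl]-5,7,3',4'-tetra-O-benzyl-(+)-catechin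
Product: 20 2-(5,7,3',4'-tetra-O-benzylcatechin-8-yl)acetaldehyde
Conditions: 2 M HCl, THF, 0 °C → rt; used crude
Reagents that add atoms: water O
Why: Acid hydrolysis of the enol ether (C-protonation, hemiacetal collapse) unmasks the arylacetaldehyde.

Step 13
Reactants: 20 2-(5,7,3',4'-tetra-O-benzylcatechin-8-yl)acetaldehyde
Product: 21 2-(3-O-acetyl-5,7,3',4'-tetra-O-benzylcatechin-8-yl)vinyl acetate (E/Z mixture)
Conditions: Ac2O (4 equiv), Et3N, DMAP (cat.), CH2Cl2, 0 °C → rt
Reagents that add atoms: acetic anhydride CC(=O)OC(C)=O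
Why: One operation acetylates the secondary alcohol and O-acylates the aldehyde enolate (conjugation with the arene favours the enol acetate); the E/Z ratio is not critical because step 14 is stepwise.

Step 14
Reactants: 14 mixed O-aryl O-methyl acetal (1.0 equiv) and 21 2-(3-O-acetyl-5,7,3',4'-tetra-O-benzylcatechin-8-yl)vinyl acetate (1.5 equiv)
Product: 24 tri-O-acetyl-undeca-O-benzyl-epicatechin-(4β→8)-epifisetinidol-(4β→8)-catechin, via oxocarbenium ion 22 (not isolated), via benzylic cation 23 (not isolated)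
Conditions: 3,3'-bis(2,4,6-triisopropylphenyl)-BINOL N-triflylphosphoramide (10 mol %; acid antipode chosen for 2R in M), 5 Å MS, CH2Cl2, −78 → −40 °C
Reagents that add atoms: none
Why: Proposed new method: the chiral N-triflylphosphoramide protonates the methoxy oxygen of 14 (the more basic acetal oxygen), methanol leaves into the sieves and both acetal epimers converge on the planar O-aryl oxocarbenium 22 held as a contact ion pair with the chiral anion, C3 of 21 then adds to C2 (Prins step; C3 is the nucleophilic terminus because the acetyl group damps donation from the enol oxygen while the 2,4,6-trioxygenated ring A of B stabilises the charge at C4 as the quinone-methide-type cation 23), and C4a of the resorcinol ring closes on C4 (Friedel–Crafts) with return of the proton to the catalyst. The closest known reaction types are the Lewis-acid oxa-Povarov reaction of O-aryl O-alkyl acetals with styrenes (formal [4+2] of the cationic 2-oxa-diene C4a=C8a–O1=C2 with a C=C bond, giving 2,4-diarylchromans) and chiral-anion-directed additions of π-nucleophiles to acetal-derived oxocarbenium ions; new are the enol ester as 2π partner and catalyst control between two large chiral fragments. The one ring formed, pyran ring C of M, closes by 6-exo-trig attack of arene carbon C4a on the exocyclic cationic C4 of 23. C2: the anion covers the Re face of 22 so that the alkene adds to the Si face (2R); C3: an open antiperiplanar transition state with the acetoxy group gauche to the small C2–H (syn topicity, as in additions of γ-alkoxyallyl stannanes to activated aldehydes), reachable from either double-bond isomer of 21, gives the 2,3-cis relation; C4: in 23 the C3–H lies in the cation plane (allylic 1,3-strain with the ortho oxygens of ring A of B) and C4a, delivered through C2, adds anti to the acetoxy group, whose reversible dioxolanylium participation favours the same 3,4-trans (4β) outcome. The step needs (i) ionisation of OMe and not OAr, secured by oxygen basicity, (ii) attack by C3 of 21 rather than by the free C6 of its ring A or by ring A of T, secured by the two benzyloxy groups flanking those positions and by the excess of 21, and (iii) closure at C4a only, secured because the other ortho carbon C8 carries T and C4a is activated by O1 and the para 7-benzyloxy group.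

Step 15
Reactants: 24 tri-O-acetyl-undeca-O-benzyl-epicatechin-(4β→8)-epifisetinidol-(4β→8)-catechin
Product: 25 undeca-O-benzyl-epicatechin-(4β→8)-epifisetinidol-(4β→8)-catechin
Conditions: NaOMe (cat.), MeOH/THF, rt → 40 °C
Reagents that add atoms: none
Why: Zemplén transesterification removes the three secondary acetates; with every phenol benzylated no quinone methide can form, so C2 of each unit should be configurationally safe under base.

Step 16
Reactants: 25 undeca-O-benzyl-epicatechin-(4β→8)-epifisetinidol-(4β→8)-catechin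
Product: 26 epicatechin-(4β→8)-epifisetinidol-(4β→8)-catechin (CNP0270097.1)
Conditions: H2 (1 atm), 20 % Pd(OH)2/C, THF/MeOH/H2O, rt
Reagents that add atoms: none
Why: Neutral hydrogenolysis of the eleven benzyl ethers, conditions under which benzylated oligomeric flavan-3-ols are expected to keep their interflavan bonds and stereocentres.

**Compound list**

1 | (−)-epicatechin | Oc1cc(O)c2c(c1)O[C@H](c1ccc(O)c(O)c1)[C@H](O)C2 | starting material
2 | 5,7,3',4'-tetra-O-benzyl-(−)-epicatechin | c3ccccc3COc1cc(OCc3ccccc3)c2c(c1)O[C@H](c1ccc(OCc3ccccc3)c(OCc3ccccc3)c1)[C@H](O)C2 | intermediate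
3 | 3-O-acetyl-5,7,3',4'-tetra-O-benzyl-(−)-epicatechin | c3ccccc3COc1cc(OCc3ccccc3)c2c(c1)O[C@H](c1ccc(OCc3ccccc3)c(OCc3ccccc3)c1)[C@H](OC(C)=O)C2 | intermediate
4 | 3-O-acetyl-4β-(2-ethoxyethoxy)-5,7,3',4'-tetra-O-benzyl-(−)-epicatechin (2R,3R,4S; 3,4-trans) | c3ccccc3COc1cc(OCc3ccccc3)c2c(c1)O[C@H](c1ccc(OCc3ccccc3)c(OCc3ccccc3)c1)[C@H](OC(C)=O)[C@H]2OCCOCC | intermediate
5 | cyclohexane-1,3-dione | O=C1CCCC(=O)C1 | starting material
6 | 2-(3-O-acetyl-5,7,3',4'-tetra-O-benzylepicatechin-4β-yl)cyclohexane-1,3-dione (drawn as diketone) | c3ccccc3COc1cc(OCc3ccccc3)c2c(c1)O[C@H](c1ccc(OCc3ccccc3)c(OCc3ccccc3)c1)[C@H](OC(C)=O)[C@H]2C4C(=O)CCCC4=O | intermediate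
7 | 3-benzyloxy-2-(3-O-acetyl-5,7,3',4'-tetra-O-benzylepicatechin-4β-yl)cyclohex-2-en-1-one | c3ccccc3COc1cc(OCc3ccccc3)c2c(c1)O[C@H](c1ccc(OCc3ccccc3)c(OCc3ccccc3)c1)[C@H](OC(C)=O)[C@H]2C4=C(OCc3ccccc3)CCCC4=O | intermediate
8 | 1-benzyloxy-3-(trimethylsilyloxy)-2-(3-O-acetyl-5,7,3',4'-tetra-O-benzylepicatechin-4β-yl)cyclohexa-1,3-diene (silyl dienol ether, not isolated) | c3ccccc3COc1cc(OCc3ccccc3)c2c(c1)O[C@H](c1ccc(OCc3ccccc3)c(OCc3ccccc3)c1)[C@H](OC(C)=O)[C@H]2C4=C(OCc3ccccc3)CCC=C4O[Si](C)(C)C | intermediate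
9 | [3-benzyloxy-2-(3-O-acetyl-5,7,3',4'-tetra-O-benzylepicatechin-4β-yl)phenoxy]trimethylsilane (aryl silyl ether, not isolated) | c3ccccc3COc1cc(OCc3ccccc3)c2c(c1)O[C@H](c1ccc(OCc3ccccc3)c(OCc3ccccc3)c1)[C@H](OC(C)=O)[C@H]2c4c(OCc3ccccc3)cccc4O[Si](C)(C)C | intermediate
10 | 3-benzyloxy-2-(3-O-acetyl-5,7,3',4'-tetra-O-benzylepicatechin-4β-yl)phenol | c3ccccc3COc1cc(OCc3ccccc3)c2c(c1)O[C@H](c1ccc(OCc3ccccc3)c(OCc3ccccc3)c1)[C@H](OC(C)=O)[C@H]2c4c(OCc3ccccc3)cccc4O | intermediate
11 | 3,4-bis(benzyloxy)benzaldehyde | O=Cc1ccc(OCc3ccccc3)c(OCc3ccccc3)c1 | starting material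
12 | 3,4-bis(benzyloxy)benzaldehyde dimethyl acetal | COC(OC)c1ccc(OCc3ccccc3)c(OCc3ccccc3)c1 | intermediate
13 | 1,2-bis(benzyloxy)-4-[chloro(methoxy)methyl]benzene (α-chloro ether, not isolated) | COC(Cl)c1ccc(OCc3ccccc3)c(OCc3ccccc3)c1 | intermediate
14 | 1-benzyloxy-3-{[3,4-bis(benzyloxy)phenyl](methoxy)methoxy}-2-(3-O-acetyl-5,7,3',4'-tetra-O-benzylepicatechin-4β-yl)benzene (both epimers at the acetal carbon) | c3ccccc3COc1cc(OCc3ccccc3)c2c(c1)O[C@H](c1ccc(OCc3ccccc3)c(OCc3ccccc3)c1)[C@H](OC(C)=O)[C@H]2c4c(OCc3ccccc3)cccc4OC(OC)c1ccc(OCc3ccccc3)c(OCc3ccccc3)c1 | intermediate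
15 | (+)-catechin | Oc1cc(O)c2c(c1)O[C@H](c1ccc(O)c(O)c1)[C@@H](O)C2 | starting material
16 | 5,7,3',4'-tetra-O-benzyl-(+)-catechin | c3ccccc3COc1cc(OCc3ccccc3)c2c(c1)O[C@H](c1ccc(OCc3ccccc3)c(OCc3ccccc3)c1)[C@@H](O)C2 | intermediate
17 | 8-bromo-5,7,3',4'-tetra-O-benzyl-(+)-catechin | c3ccccc3COc1cc(OCc3ccccc3)c2c(c1Br)O[C@H](c1ccc(OCc3ccccc3)c(OCc3ccccc3)c1)[C@@H](O)C2 | intermediate
18 | (E)-2-(2-ethoxyvinyl)-4,4,5,5-tetramethyl-1,3,2-dioxaborolane | CCO/C=C/B1OC(C)(C)C(C)(C)O1 | starting material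
19 | 8-[(E)-2-ethoxyvinyl]-5,7,3',4'-tetra-O-benzyl-(+)-catechin | c3ccccc3COc1cc(OCc3ccccc3)c2c(c1/C=C/OCC)O[C@H](c1ccc(OCc3ccccc3)c(OCc3ccccc3)c1)[C@@H](O)C2 | intermediate
20 | 2-(5,7,3',4'-tetra-O-benzylcatechin-8-yl)acetaldehyde | c3ccccc3COc1cc(OCc3ccccc3)c2c(c1CC=O)O[C@H](c1ccc(OCc3ccccc3)c(OCc3ccccc3)c1)[C@@H](O)C2 | intermediate
21 | 2-(3-O-acetyl-5,7,3',4'-tetra-O-benzylcatechin-8-yl)vinyl acetate (E/Z mixture) | c3ccccc3COc1cc(OCc3ccccc3)c2c(c1C=COC(C)=O)O[C@H](c1ccc(OCc3ccccc3)c(OCc3ccccc3)c1)[C@@H](OC(C)=O)C2 | intermediate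
22 | O-aryl oxocarbenium ion from 14 (not isolated) | c3ccccc3COc1cc(OCc3ccccc3)c2c(c1)O[C@H](c1ccc(OCc3ccccc3)c(OCc3ccccc3)c1)[C@H](OC(C)=O)[C@H]2c4c(OCc3ccccc3)cccc4[O+]=Cc1ccc(OCc3ccccc3)c(OCc3ccccc3)c1 | intermediate
23 | benzylic (quinone-methide-type) cation after C2–C3 bond formation (not isolated) | c3ccccc3COc1cc(OCc3ccccc3)c2c(c1)O[C@H](c1ccc(OCc3ccccc3)c(OCc3ccccc3)c1)[C@H](OC(C)=O)[C@H]2c4c(OCc3ccccc3)cccc4O[C@H](c1ccc(OCc3ccccc3)c(OCc3ccccc3)c1)[C@H](OC(C)=O)[CH+]c1c(OCc3ccccc3)cc(OCc3ccccc3)c2c1O[C@H](c1ccc(OCc3ccccc3)c(OCc3ccccc3)c1)[C@@H](OC(C)=O)C2 | intermediate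
24 | tri-O-acetyl-undeca-O-benzyl-epicatechin-(4β→8)-epifisetinidol-(4β→8)-catechin (all phenols benzylated, the three 3-OH acetylated) | c3ccccc3COc1cc(OCc3ccccc3)c2c(c1)O[C@H](c1ccc(OCc3ccccc3)c(OCc3ccccc3)c1)[C@H](OC(C)=O)[C@H]2c1c(OCc3ccccc3)ccc2c1O[C@H](c1ccc(OCc3ccccc3)c(OCc3ccccc3)c1)[C@H](OC(C)=O)[C@H]2c1c(OCc3ccccc3)cc(OCc3ccccc3)c2c1O[C@H](c1ccc(OCc3ccccc3)c(OCc3ccccc3)c1)[C@@H](OC(C)=O)C2 | intermediate
25 | undeca-O-benzyl-epicatechin-(4β→8)-epifisetinidol-(4β→8)-catechin | c3ccccc3COc1cc(OCc3ccccc3)c2c(c1)O[C@H](c1ccc(OCc3ccccc3)c(OCc3ccccc3)c1)[C@H](O)[C@H]2c1c(OCc3ccccc3)ccc2c1O[C@H](c1ccc(OCc3ccccc3)c(OCc3ccccc3)c1)[C@H](O)[C@H]2c1c(OCc3ccccc3)cc(OCc3ccccc3)c2c1O[C@H](c1ccc(OCc3ccccc3)c(OCc3ccccc3)c1)[C@@H](O)C2 | intermediate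
26 | epicatechin-(4β→8)-epifisetinidol-(4β→8)-catechin (CNP0270097.1) | Oc1cc(O)c2c(c1)O[C@H](c1ccc(O)c(O)c1)[C@H](O)[C@H]2c1c(O)ccc2c1O[C@H](c1ccc(O)c(O)c1)[C@H](O)[C@H]2c1c(O)cc(O)c2c1O[C@H](c1ccc(O)c(O)c1)[C@@H](O)C2 | target

**Summary**

Total steps: 16. Longest linear sequence: 10 steps (1–6, 8, 14, 15, 16).

Steps most likely to fail:

1. Step 14 (Proposed new method). The ion pair may be attacked without facial discrimination, the enol acetate may be protonated or oligomerised faster than it adds, or cation 23 may be captured by other arenes before C4a closes. Fallback with known reactions only, setting out from phenol 10 and aldehyde 11, using 16, and returning at 25: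
   - 11 is homologated with (triphenylphosphoranylidene)acetaldehyde (toluene, 80 °C) to (E)-3-[3,4-bis(benzyloxy)phenyl]prop-2-enal F1.
   - 10 and F1 are condensed with PhB(OH)2 and catalytic propionic acid in refluxing toluene (boronate-templated ortho-hydroxyalkylation, o-quinone methide, oxa-6π closure) to the flav-3-ene F2 as both C2 epimers.
   - Hydroboration (BH3·SMe2, then NaBO3) anti to the 2-aryl group gives the 2,3-trans flavan-3-ol F3, where the C2 epimers are separated.
   - Dess–Martin oxidation gives the flavan-3-one F4, and L-Selectride (−78 °C) gives the 2,3-cis alcohol F5.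
   - DDQ/2-ethoxyethanol gives the 4β ether F6.
   - TMSOTf-mediated coupling with excess 16 (−78 °C, attack by C8 anti to the 3-oxygen) gives the mono-acetate trimer F7, which the conditions of step 15 convert into 25.

2. Step 6. Enolisation may be incomplete or unselective, and DDQ may over-oxidise at the doubly benzylic T-C4–H or at benzyl ethers. Fallback from 7, returning at 10: LiHMDS (1.05 equiv, THF, −78 °C) and PhSeCl give the 6-(phenylselanyl) enone F8. H2O2/pyridine (CH2Cl2, 0 °C) then triggers selenoxide syn-elimination to the cross-conjugated dienone, which tautomerises to 10. This replaces hydride abstraction by stoichiometric α'-functionalisation and elimination.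

3. Step 4. The dione enol is a weak π-nucleophile, so O-alkylation, elimination to the flav-3-ene or self-condensation through ring A of a second molecule of 4 may outrun C-alkylation. Fallback from 4, returning at 6: 4 is ionised with catalytic camphorsulfonic acid (MeCN, 0 °C) in the presence of commercial 3-aminocyclohex-2-en-1-one, a far stronger carbon nucleophile at C2, to give the enaminone F9. Hydrolysis (1 M HCl, THF, rt) returns dione 6.

Further compounds

F1 | step 14 | (E)-3-[3,4-bis(benzyloxy)phenyl]prop-2-enal | O=C/C=C/c1ccc(OCc3ccccc3)c(OCc3ccccc3)c1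
F2 | step 14 | 7-benzyloxy-2-[3,4-bis(benzyloxy)phenyl]-8-(3-O-acetyl-5,7,3',4'-tetra-O-benzylepicatechin-4β-yl)-2H-chromene (both C2 epimers) | c3ccccc3COc1cc(OCc3ccccc3)c2c(c1)O[C@H](c1ccc(OCc3ccccc3)c(OCc3ccccc3)c1)[C@H](OC(C)=O)[C@H]2c1c(OCc3ccccc3)ccc2c1OC(c1ccc(OCc3ccccc3)c(OCc3ccccc3)c1)C=C2
F3 | step 14 | 3-O-acetyl-tetra-O-benzylepicatechin-(4β→8)-tri-O-benzylfisetinidol (M unit 2,3-trans, C2 as in the target) | c3ccccc3COc1cc(OCc3ccccc3)c2c(c1)O[C@H](c1ccc(OCc3ccccc3)c(OCc3ccccc3)c1)[C@H](OC(C)=O)[C@H]2c1c(OCc3ccccc3)ccc2c1O[C@H](c1ccc(OCc3ccccc3)c(OCc3ccccc3)c1)[C@@H](O)C2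
F4 | step 14 | corresponding M-unit flavan-3-one | c3ccccc3COc1cc(OCc3ccccc3)c2c(c1)O[C@H](c1ccc(OCc3ccccc3)c(OCc3ccccc3)c1)[C@H](OC(C)=O)[C@H]2c1c(OCc3ccccc3)ccc2c1O[C@H](c1ccc(OCc3ccccc3)c(OCc3ccccc3)c1)C(=O)C2
F5 | step 14 | 3-O-acetyl-tetra-O-benzylepicatechin-(4β→8)-tri-O-benzylepifisetinidol (M unit 2,3-cis) | c3ccccc3COc1cc(OCc3ccccc3)c2c(c1)O[C@H](c1ccc(OCc3ccccc3)c(OCc3ccccc3)c1)[C@H](OC(C)=O)[C@H]2c1c(OCc3ccccc3)ccc2c1O[C@H](c1ccc(OCc3ccccc3)c(OCc3ccccc3)c1)[C@H](O)C2
F6 | step 14 | 4β-(2-ethoxyethoxy) ether of F5 at C4 of the M unit (3,4-trans) | c3ccccc3COc1cc(OCc3ccccc3)c2c(c1)O[C@H](c1ccc(OCc3ccccc3)c(OCc3ccccc3)c1)[C@H](OC(C)=O)[C@H]2c1c(OCc3ccccc3)ccc2c1O[C@H](c1ccc(OCc3ccccc3)c(OCc3ccccc3)c1)[C@H](O)[C@H]2OCCOCC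
F7 | step 14 | mono-O-acetyl (T-3-O) undeca-O-benzyl-epicatechin-(4β→8)-epifisetinidol-(4β→8)-catechin | c3ccccc3COc1cc(OCc3ccccc3)c2c(c1)O[C@H](c1ccc(OCc3ccccc3)c(OCc3ccccc3)c1)[C@H](OC(C)=O)[C@H]2c1c(OCc3ccccc3)ccc2c1O[C@H](c1ccc(OCc3ccccc3)c(OCc3ccccc3)c1)[C@H](O)[C@H]2c1c(OCc3ccccc3)cc(OCc3ccccc3)c2c1O[C@H](c1ccc(OCc3ccccc3)c(OCc3ccccc3)c1)[C@@H](O)C2
F8 | step 6 | 3-benzyloxy-6-(phenylselanyl)-2-(3-O-acetyl-5,7,3',4'-tetra-O-benzylepicatechin-4β-yl)cyclohex-2-en-1-one | c3ccccc3COc1cc(OCc3ccccc3)c2c(c1)O[C@H](c1ccc(OCc3ccccc3)c(OCc3ccccc3)c1)[C@H](OC(C)=O)[C@H]2C4=C(OCc3ccccc3)CCC([Se]c5ccccc5)C4=O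
F9 | step 4 | 3-amino-2-(3-O-acetyl-5,7,3',4'-tetra-O-benzylepicatechin-4β-yl)cyclohex-2-en-1-one | c3ccccc3COc1cc(OCc3ccccc3)c2c(c1)O[C@H](c1ccc(OCc3ccccc3)c(OCc3ccccc3)c1)[C@H](OC(C)=O)[C@H]2C4=C(N)CCCC4=O
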